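**Retrosynthetic overview**

1. Ring B numbering: C1 carries the ketone carbon, C2 OH, C3 H, C4 OH, C5 prenyl, C6 OMe. Ring A is the 4-hydroxy-3-methoxyphenyl group. Both benzene rings are bought intact, so no ring is formed.
2. Last disconnections: two MOM ethers (ring B C4–O, ring A C4–O). The C5 prenyl group is traced back by a para-Claisen–Cope shift to an O-prenyl ether on the C2 oxygen, since C5 is para to C2.
3. Key disconnection: the ketone carbon–C1 bond together with the C2–O bond. A 3-methoxy-5-(methoxymethoxy)benzyne (triple bond C1≡C2) inserts into the C(=O)–OH bond of MOM-protected vanillic acid, and the phenoxide is capped in the same flask with prenyl bromide (three components).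
4. Enabling feature: ring B is an ortho-hydroxyaryl ketone (C2–OH next to the C1 aroyl carbon) whose other neighbour, C6, carries OMe. The phenol oxygen can therefore come from the acid, and the C6 methoxy group polarises the aryne so that oxygen goes to C2 and the acyl carbon to C1.
5. The aryne precursor comes from commercial 3-methoxy-2-(trimethylsilyl)phenyl triflate by meta C–H borylation/oxidation and MOM protection; the acid comes from vanillic acid.

Key step: step 4

Remark on the chemistry: the target has no stereogenic element (no stereocentre, and the prenyl alkene carries two identical methyl groups), so it is achiral and no stereocontrol is required.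

**Route**

Step 1
Reactants: 1 vanillic acid (4-hydroxy-3-methoxybenzoic acid)
Product: 3 3-methoxy-4-(methoxymethoxy)benzoic acid, via MOM ester 2 (not isolated)
Conditions: MOMCl (2.4 equiv), iPr2NEt, CH2Cl2, 0 °C to rt; then LiOH, THF/H2O, rt; aq. HCl to pH 4, 0 °C
Reagents that add atoms: chloromethyl methyl ether (MOMCl), COCCl
Why: Williamson-type O-alkylation of phenoxide and carboxylate with MOMCl, followed by saponification of the methoxymethyl ester (an acyl acetal far more labile to hydroxide than the aryl MOM ether), should leave only the phenol protected.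

Step 2
Reactants: 4 3-methoxy-2-(trimethylsilyl)phenyl trifluoromethanesulfonate
Product: 6 5-hydroxy-3-methoxy-2-(trimethylsilyl)phenyl trifluoromethanesulfonate, via arylboronate 5 (not isolated)
Conditions: [Ir(OMe)(cod)]2 (cat.), dtbpy, B2pin2, THF, 80 °C; then Oxone, acetone/H2O, rt
Reagents that add atoms: bis(pinacolato)diboron, CC1(C)OB(OC1(C)C)B1OC(C)(C)C(C)(C)O1 (boron of intermediate 5); Oxone (potassium peroxymonosulfate), [K+].OOS(=O)(=O)[O-] (the phenol oxygen)
Why: Iridium-catalysed aromatic C–H borylation is sterically controlled and should take the only C–H bond without an ortho substituent (C5, meta to both OTf and OMe), and Oxone oxidation of the C–B bond in the same flask (one-pot C–H borylation/oxidation) should give the phenol without touching the aryl triflate or the C–Si bond.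

Step 3
Reactants: 6 5-hydroxy-3-methoxy-2-(trimethylsilyl)phenyl trifluoromethanesulfonate
Product: 7 3-methoxy-5-(methoxymethoxy)-2-(trimethylsilyl)phenyl trifluoromethanesulfonate
Conditions: MOMCl, iPr2NEt, CH2Cl2, 0 °C to rt
Reagents that add atoms: chloromethyl methyl ether (MOMCl), COCCl
Why: Standard MOM ether formation on a phenol with an amine base; the triflate and the aryl silane are inert to these fluoride-free, non-nucleophilic conditions.

Step 4
Reactants: 7 3-methoxy-5-(methoxymethoxy)-2-(trimethylsilyl)phenyl trifluoromethanesulfonate; 3 3-methoxy-4-(methoxymethoxy)benzoic acid; 8 prenyl bromide (1-bromo-3-methylbut-2-ene)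
Product: 11 (2-methoxy-4-(methoxymethoxy)-6-prenyloxyphenyl)(3-methoxy-4-(methoxymethoxy)phenyl)methanone, via aryne 9 (not isolated), via hydroxy ketone 10 (not isolated)
Conditions: CsF, THF, 125 °C (sealed tube); then 8, Cs2CO3, DMF, 50 °C (same flask)
Reagents that add atoms: none
Why: Fluoride removes the trimethylsilyl group of 7 and triflate leaves, giving aryne 9; the cesium carboxylate of 3 adds through oxygen to the aryne carbon remote from the methoxy group (the future C2), and the aryl anion formed at C1 attacks the ester carbonyl just created (transient four-membered benzoxetene alkoxide, 4-exo-trig), which reopens by C–O cleavage to the ketone phenoxide of 10, a net insertion of the aryne into the C(=O)–O bond that forms the aroyl–C1 bond and the C2–O bond at once. The closest known reaction type is the fluoride-induced C–O insertion of arynes into carboxylic acids to give ortho-hydroxyaryl ketones (an aryne-triggered anionic Fries-type 1,3 O-to-C acyl shift), followed here in the same flask by Williamson O-alkylation of the phenoxide with 8. No ring of the product is closed and no stereocentre is formed. The step needs regioselective addition to the unsymmetrical aryne, which is secured by the inductively withdrawing C6 methoxy group next to the triple bond: it distorts the aryne so that the nucleophile enters meta to it and the negative charge develops ortho to it, while the C4 methoxymethoxy group, further away, should have only a weak influence. It also needs acyl transfer to outrun protonation of the aryl anion, which the high temperature and the intramolecular geometry favour, and O- over C-alkylation of the phenoxide, which the cesium counter-ion in a dipolar aprotic medium favours.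

Step 5
Reactants: 11 (2-methoxy-4-(methoxymethoxy)-6-prenyloxyphenyl)(3-methoxy-4-(methoxymethoxy)phenyl)methanone
Product: 14 (2-hydroxy-6-methoxy-4-(methoxymethoxy)-5-prenylphenyl)(3-methoxy-4-(methoxymethoxy)phenyl)methanone, via ortho-dienone 12 (not isolated), via para-dienone 13 (not isolated)
Conditions: PhNEt2, 200 °C
Reagents that add atoms: none
Why: Thermal para-Claisen–Cope sequence: a [3,3] shift of the aryl prenyl ether to the only free ortho carbon C3 gives dienone 12 with a 1,1-dimethylallyl group, whose congestion next to the C4 OMOM group should favour a second [3,3] (Cope) shift to C5, and tautomerisation of 13 restores the hydrogen-bonded phenol with a normal prenyl group para to the C2 oxygen.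

Step 6
Reactants: 14 (2-hydroxy-6-methoxy-4-(methoxymethoxy)-5-prenylphenyl)(3-methoxy-4-(methoxymethoxy)phenyl)methanone
Product: 15 (2,4-dihydroxy-6-methoxy-5-prenylphenyl)(4-hydroxy-3-methoxyphenyl)methanone (target)
Conditions: aq. HCl (3 M), MeOH, rt to 40 °C
Reagents that add atoms: none
Why: Acid-catalysed acetal exchange (MOM ether solvolysis) in methanol should release both phenols; mild acid and low temperature are chosen because the prenyl alkene next to the freed C4 hydroxyl is prone to acid-catalysed chroman formation.

**Compound list**

1 | vanillic acid (4-hydroxy-3-methoxybenzoic acid) | COc1cc(C(=O)O)ccc1O | starting material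
2 | methoxymethyl 3-methoxy-4-(methoxymethoxy)benzoate (formed in the flask) | COCOC(=O)c1ccc(OCOC)c(OC)c1 | intermediate
3 | 3-methoxy-4-(methoxymethoxy)benzoic acid | COCOc1ccc(C(=O)O)cc1OC | intermediate
4 | 3-methoxy-2-(trimethylsilyl)phenyl trifluoromethanesulfonate | COc1cccc(OS(=O)(=O)C(F)(F)F)c1[Si](C)(C)C | starting material
5 | 3-methoxy-5-(4,4,5,5-tetramethyl-1,3,2-dioxaborolan-2-yl)-2-(trimethylsilyl)phenyl trifluoromethanesulfonate (formed in the flask) | COc1cc(B2OC(C)(C)C(C)(C)O2)cc(OS(=O)(=O)C(F)(F)F)c1[Si](C)(C)C | intermediate
6 | 5-hydroxy-3-methoxy-2-(trimethylsilyl)phenyl trifluoromethanesulfonate | COc1cc(O)cc(OS(=O)(=O)C(F)(F)F)c1[Si](C)(C)C | intermediate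
7 | 3-methoxy-5-(methoxymethoxy)-2-(trimethylsilyl)phenyl trifluoromethanesulfonate | COCOc1cc(OC)c([Si](C)(C)C)c(OS(=O)(=O)C(F)(F)F)c1 | intermediate
8 | prenyl bromide (1-bromo-3-methylbut-2-ene) | CC(C)=CCBr | starting material
9 | 3-methoxy-5-(methoxymethoxy)benzyne (formed in the flask) | C1#CC(OC)=CC(OCOC)=C1 | intermediate
10 | (2-hydroxy-6-methoxy-4-(methoxymethoxy)phenyl)(3-methoxy-4-(methoxymethoxy)phenyl)methanone (formed in the flask) | COCOc1ccc(C(=O)c2c(O)cc(OCOC)cc2OC)cc1OC | intermediate
11 | (2-methoxy-4-(methoxymethoxy)-6-prenyloxyphenyl)(3-methoxy-4-(methoxymethoxy)phenyl)methanone | COCOc1ccc(C(=O)c2c(OCC=C(C)C)cc(OCOC)cc2OC)cc1OC | intermediate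
12 | ortho-dienone: 2-aroyl-3-methoxy-5-(methoxymethoxy)-6-(2-methylbut-3-en-2-yl)cyclohexa-2,4-dien-1-one, aroyl = 3-methoxy-4-(methoxymethoxy)benzoyl (formed in the flask, transient sp3 centre racemic) | COCOc1ccc(C(=O)C2=C(OC)C=C(OCOC)C(C(C)(C)C=C)C2=O)cc1OC | intermediate
13 | para-dienone: 2-aroyl-3-methoxy-5-(methoxymethoxy)-4-prenylcyclohexa-2,5-dien-1-one, aroyl = 3-methoxy-4-(methoxymethoxy)benzoyl (formed in the flask, transient sp3 centre racemic) | COCOc1ccc(C(=O)C2=C(OC)C(CC=C(C)C)C(OCOC)=CC2=O)cc1OC | intermediate
14 | (2-hydroxy-6-methoxy-4-(methoxymethoxy)-5-prenylphenyl)(3-methoxy-4-(methoxymethoxy)phenyl)methanone | COCOc1ccc(C(=O)c2c(O)cc(OCOC)c(CC=C(C)C)c2OC)cc1OC | intermediate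
15 | (2,4-dihydroxy-6-methoxy-5-prenylphenyl)(4-hydroxy-3-methoxyphenyl)methanone | COc1cc(C(=O)c2c(O)cc(O)c(CC=C(C)C)c2OC)ccc1O | target

**Summary**

Total step count: 6. Longest linear sequence: 5 steps (4 → 6 → 7 → 11 → 14 → 15); step 1 is a one-step side branch.

**Steps most likely to fail**

Step 4 (aryne C–O insertion with in-flask prenylation).
- What may go wrong: protonation of the aryl anion before it reaches the ester carbonyl, so that the sequence stops at the aryl ester stage; consumption of the aryne by ene reaction or by addition of the product phenoxide; C- instead of O-alkylation in the quench.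
- Fallback (Friedel–Crafts logic in place of aryne chemistry): it sets out from 1, which is condensed with commercial 5-methoxyresorcinol F1 in Eaton's reagent (P2O5/MeSO3H, 60–80 °C). Acylation para to one hydroxyl and ortho to the other should give (2,4-dihydroxy-6-methoxyphenyl)(4-hydroxy-3-methoxyphenyl)methanone F2, to be separated from the isomer acylated between the two hydroxyls. MOMCl (2.1 equiv)/iPr2NEt should then protect the two hydroxyls that are not hydrogen-bonded to the ketone and give 10. Compound 10 with 8 and K2CO3 in acetone should give 11, where the fallback rejoins the route.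

Step 5 (para-Claisen–Cope).
- What may go wrong: stalling after the first [3,3] shift, when enolisation of the ortho-dienone outruns the Cope step and leaves a 1,1-dimethylallyl group at C3; thermal loss of the prenyl group.
- Fallback (blocking-group strategy): it sets out from 10, obtained by running step 4 without the prenyl bromide quench. NBS (CH2Cl2/MeCN, 0 °C) is expected to brominate ortho to the chelated hydroxyl and give (3-bromo-2-hydroxy-6-methoxy-4-(methoxymethoxy)phenyl)(3-methoxy-4-(methoxymethoxy)phenyl)methanone F3. Alkylation with 8 and K2CO3 in acetone should give the prenyl ether F4. On heating (PhNEt2, 180–200 °C), with both ortho positions substituted the dienone can only pass the allyl unit on to C5, which should give the bromo prenyl phenol F5. Hydrodebromination (Pd(OAc)2/PPh3, HCO2H/Et3N, DMF, 60–80 °C), which spares the trisubstituted alkene, should give 14, where the fallback rejoins the route.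

Step 6 (MOM removal).
- What may go wrong: under Brønsted acid the freed C4 hydroxyl adds across the protonated prenyl alkene (chroman formation), or the alkene takes up water or methanol.
- Fallback (acid-free endgame with a change of protecting group): it sets out from 10, whose MOM groups are removed with HCl/MeOH while no prenyl group is present, giving the triphenol ketone F2 (the same compound as in the fallback for step 4). Ac2O (2 equiv)/pyridine at 0 °C should acetylate the two hydroxyls that are not hydrogen-bonded and give the diacetate F6. Mitsunobu etherification of the remaining C2 hydroxyl with 3-methylbut-2-en-1-ol (PPh3, DIAD, THF) should give the prenyl ether F7. A Eu(fod)3-catalysed para-Claisen–Cope shift (CHCl3, 60 °C) should give the C5-prenyl diacetate F8. K2CO3 in MeOH at rt should then remove both acetates and give 15 directly.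

**Further compounds**

F1 | step 4 | 5-methoxyresorcinol (5-methoxybenzene-1,3-diol) | COc1cc(O)cc(O)c1
F2 | step 4 | (2,4-dihydroxy-6-methoxyphenyl)(4-hydroxy-3-methoxyphenyl)methanone | COc1cc(C(=O)c2c(O)cc(O)cc2OC)ccc1O
F3 | step 5 | (3-bromo-2-hydroxy-6-methoxy-4-(methoxymethoxy)phenyl)(3-methoxy-4-(methoxymethoxy)phenyl)methanone | COCOc1ccc(C(=O)c2c(O)c(Br)c(OCOC)cc2OC)cc1OC
F4 | step 5 | (3-bromo-6-methoxy-4-(methoxymethoxy)-2-prenyloxyphenyl)(3-methoxy-4-(methoxymethoxy)phenyl)methanone | COCOc1ccc(C(=O)c2c(OCC=C(C)C)c(Br)c(OCOC)cc2OC)cc1OC
F5 | step 5 | (3-bromo-2-hydroxy-6-methoxy-4-(methoxymethoxy)-5-prenylphenyl)(3-methoxy-4-(methoxymethoxy)phenyl)methanone | COCOc1ccc(C(=O)c2c(O)c(Br)c(OCOC)c(CC=C(C)C)c2OC)cc1OC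
F6 | step 6 | 4-(4-acetoxy-2-hydroxy-6-methoxybenzoyl)-2-methoxyphenyl acetate | CC(=O)Oc1ccc(C(=O)c2c(O)cc(OC(C)=O)cc2OC)cc1OC
F7 | step 6 | 4-(4-acetoxy-2-methoxy-6-prenyloxybenzoyl)-2-methoxyphenyl acetate | CC(=O)Oc1ccc(C(=O)c2c(OCC=C(C)C)cc(OC(C)=O)cc2OC)cc1OC
F8 | step 6 | 4-(4-acetoxy-6-hydroxy-2-methoxy-3-prenylbenzoyl)-2-methoxyphenyl acetate | CC(=O)Oc1ccc(C(=O)c2c(O)cc(OC(C)=O)c(CC=C(C)C)c2OC)cc1OC
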